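**Overview**

Retrosynthesis: the benzoate C–O bonds at C3 and C7 are cut first, then the C1–O/C7–O pair (a diol from a C1=C7 methylidene group), then C1=C7 (from a C1 ketone, itself an unmasked nitro carbon), then, as the strategic cut, both ring bonds C1–C2 and C1–C6 (nitromethane plus a C2–C6 dialdehyde), which is traced back to the C=C bond of a cyclopentene.
Enabling feature: in the single cyclohexane ring, C1 lies between the carbinol carbons C2 and C6, and the C–O bonds at C6, C1, C2 and C3 are all trans (all equatorial in one chair), so C1 can arrive as the carbon of nitromethane, joined under equilibrating conditions to both formyl carbons of a C2–C3–C4–C5–C6 1,5-dialdehyde.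
Forward: meso-cyclopentene oxide is desymmetrised to an (R)-cyclopentenyl ether, the five-membered ring is opened by ozonolysis to the acyclic dialdehyde, and the cyclohexane, the only ring of the target, is closed once by a [5+1] double nitroaldol; nitro to ketone, methylenation, dihydroxylation and benzoylation follow without further ring formation.
Stereochemistry: C3 comes from the catalytic desymmetrisation; C2 and C6 are relayed from C3 by thermodynamic control in the double Henry step; C1 is set last by an osmylation delivered by the free C3 hydroxyl, which lies cis to the C1 hydroxyl to be made.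

Key step: step 4

Remark on numbering: C1–C7 in the text are the target locants (C1 quaternary carbinol carbon, C2 CHOH next to C3, C3 CHOBz, C4 and C5 CH2, C6 CHOH, C7 exocyclic CH2); systematic names carry their own locants.
Remark on the chemistry: the C3 oxygen is carried as a 4-methoxybenzyl (PMB) ether so it can be freed oxidatively while the C1=C7 alkene is present. The free C3 hydroxyl then steers the osmylation, because undirected osmylation of a methylidenecyclohexane flanked by equatorial ethers is expected from the axial face and would give the C1 epimer.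

**Route**

Step 1
Reactants: 1 cyclopentene oxide (meso, 6-oxabicyclo[3.1.0]hexane)
Product: 2 (R)-cyclopent-2-en-1-ol
Conditions: 3-[(2,5-dimethylpyrrolidin-1-yl)methyl]-2-azabicyclo[2.2.1]heptane (5 mol%, the enantiomer that gives the R alcohol), LiN(iPr)2 (1.5 equiv), DBU, THF, 0 °C; then H2O
Reagents that add atoms: none
Why: Enantioselective base-mediated rearrangement of a meso-epoxide to an allylic alcohol, in which the chiral lithium amide removes one of the two enantiotopic syn β-hydrogens and so fixes the carbinol carbon (later C3) as R.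

Step 2
Reactants: 2 (R)-cyclopent-2-en-1-ol
Product: 3 (R)-3-[(4-methoxybenzyl)oxy]cyclopent-1-ene
Conditions: NaH, 4-methoxybenzyl chloride, Bu4NI (cat.), THF/DMF, 0 °C → rt
Reagents that add atoms: 4-methoxybenzyl chloride, COc1ccc(CCl)cc1
Why: Williamson ether synthesis on the sodium alkoxide leaves the stereocentre untouched and installs an ether that tolerates the following steps yet can later be cleaved oxidatively beside an alkene.

Step 3
Reactants: 3 (R)-3-[(4-methoxybenzyl)oxy]cyclopent-1-ene
Product: 5 (R)-2-[(4-methoxybenzyl)oxy]pentanedial, via secondary ozonide 4 (not isolated)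
Conditions: O3, CH2Cl2, −78 °C (stopped at the first blue tinge); then PPh3, −78 °C → rt; crude 5 used at once
Reagents that add atoms: ozone, [O-][O+]=O
Why: Ozonolysis with reductive work-up (Criegee mechanism) cleaves the only C=C bond much faster than ozone attacks the anisyl ring, and the neutral cold conditions do not touch the α-alkoxy stereocentre.

Step 4
Reactants: 5 (R)-2-[(4-methoxybenzyl)oxy]pentanedial, 6 nitromethane
Product: 8 (1R,2S,3R,4R)-4-[(4-methoxybenzyl)oxy]-2-nitrocyclohexane-1,3-diol (all four substituents equatorial), via open-chain nitroaldol 7 (not isolated)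
Conditions: CH3NO2 (1.3 equiv), Na2CO3 (0.1 equiv), MeOH, 0 °C → rt; AcOH; crystallisation
Reagents that add atoms: nitromethane 6, C[N+](=O)[O-]
Why: Catalytic carbonate turns nitromethane into its nitronate, which attacks one formyl group of 5 to give the open-chain nitroaldol 7; a second deprotonation at the CH2NO2 carbon and attack on the remaining formyl group complete a [5+1] annulation in which the former nitromethane carbon becomes C1, bonded to both C2 and C6. This is a double Henry (nitroaldol) cyclisation, the reaction type established for glutaraldehyde and for dialdehydes from periodate cleavage of glycosides, applied here to a dialdehyde with one α-alkoxy stereocentre. The cyclohexane, the only ring of the target, closes in the second nitroaldol as a 6-(enolexo)-exo-trig process. C1, C2 and C6 are new stereocentres governed by C3 under thermodynamic control: both additions and the protonation at C1 are reversible, so the isomers interconvert until the chair with the C3 ether, both hydroxyls and the nitro group equatorial dominates and crystallises, which places C2–O trans to C3–O and C6–O cis to C2–O. The step needs this diastereocontrol together with retention of configuration at the base-sensitive α-alkoxy aldehyde carbon C3; the first follows from the equatorial preference of the C3 substituent, the second from a weak base in catalytic amount at 0 °C in methanol, where the aldehydes are largely masked as hemiacetals and are trapped by nitronate faster than they enolise. Self-aldol cyclisation does not compete because the two formyl groups of a 1,5-dialdehyde could only close a four-membered ring, and C4 and C5 are plain methylene groups.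

Step 5
Reactants: 8 (1R,2S,3R,4R)-4-[(4-methoxybenzyl)oxy]-2-nitrocyclohexane-1,3-diol
Product: 9 (1R,2S,3R,4R)-1,3-bis[(tert-butyldimethylsilyl)oxy]-4-[(4-methoxybenzyl)oxy]-2-nitrocyclohexane
Conditions: TBSOTf (2.4 equiv), 2,6-lutidine, CH2Cl2, −78 → 0 °C
Reagents that add atoms: tert-butyldimethylsilyl triflate, CC(C)(C)[Si](C)(C)OS(=O)(=O)C(F)(F)F
Why: Silylation of both secondary hydroxyls with a silyl triflate and a weak hindered base blocks retro-Henry fragmentation in later steps and changes no stereocentre.

Step 6
Reactants: 9 (1R,2S,3R,4R)-1,3-bis[(tert-butyldimethylsilyl)oxy]-4-[(4-methoxybenzyl)oxy]-2-nitrocyclohexane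
Product: 11 (2S,3R,6R)-2,6-bis[(tert-butyldimethylsilyl)oxy]-3-[(4-methoxybenzyl)oxy]cyclohexan-1-one, via potassium nitronate 10 (not isolated)
Conditions: KOtBu (1.05 equiv), THF, −78 °C; then dimethyldioxirane (acetone solution), −78 → 0 °C
Reagents that add atoms: dimethyldioxirane, CC1(C)OO1
Why: Oxidative Nef reaction in which cold deprotonation gives the nitronate and the dioxirane oxidises its C=N bond to the ketone with loss of nitrite, so C1 becomes the carbonyl carbon while C2, C3 and C6 keep their configuration because the nitronate is consumed at low temperature before β-elimination or epimerisation can set in.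

Step 7
Reactants: 11 (2S,3R,6R)-2,6-bis[(tert-butyldimethylsilyl)oxy]-3-[(4-methoxybenzyl)oxy]cyclohexan-1-one, 12 dibromomethane
Product: 13 (1R,3R,4R)-1,3-bis[(tert-butyldimethylsilyl)oxy]-4-[(4-methoxybenzyl)oxy]-2-methylidenecyclohexane
Conditions: Zn, CH2Br2, TiCl4, THF (reagent pre-formed at 5 °C); then 11, CH2Cl2, 0 °C → rt
Reagents that add atoms: dibromomethane 12, BrCBr
Why: Takai–Lombardo methylenation with the weakly basic zinc/titanium gem-dimetallic methylene reagent converts the hindered enolisable ketone into the C1=C7 alkene without epimerisation at C2 or C6 and without β-elimination of the C3 ether.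

Step 8
Reactants: 13 (1R,3R,4R)-1,3-bis[(tert-butyldimethylsilyl)oxy]-4-[(4-methoxybenzyl)oxy]-2-methylidenecyclohexane
Product: 14 (1R,2R,4R)-2,4-bis[(tert-butyldimethylsilyl)oxy]-3-methylidenecyclohexan-1-ol
Conditions: DDQ, CH2Cl2/pH 7 phosphate buffer, 0 °C → rt
Reagents that add atoms: none
Why: Oxidative cleavage of the 4-methoxybenzyl ether by DDQ (benzylic hydride abstraction, then hydrolysis of the oxocarbenium ion) frees the C3 hydroxyl without touching the alkene or the silyl ethers.

Step 9
Reactants: 14 (1R,2R,4R)-2,4-bis[(tert-butyldimethylsilyl)oxy]-3-methylidenecyclohexan-1-ol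
Product: 16 (1S,2S,3R,6R)-2,6-bis[(tert-butyldimethylsilyl)oxy]-1-(hydroxymethyl)cyclohexane-1,3-diol, via OsO2(TMEDA) diolate 15 (not isolated)
Conditions: OsO4 (1.05 equiv), TMEDA (1.1 equiv), CH2Cl2, −78 °C; then aq. Na2SO3, THF, 50 °C
Reagents that add atoms: osmium tetroxide, O=[Os](=O)(=O)=O
Why: Hydrogen-bond-directed syn-dihydroxylation of a cyclic homoallylic alcohol with the OsO4·TMEDA complex, in which the C3 hydroxyl, axial in the ring-flipped chair that allylic strain around the methylidene group makes accessible, binds an oxo ligand and delivers both oxygens to the alkene face cis to C3–O and anti to the two silyloxy groups, so that C1–O is trans to C2–O and C6–O and C7 is axial in the all-equatorial chair of the product.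

Step 10
Reactants: 16 (1S,2S,3R,6R)-2,6-bis[(tert-butyldimethylsilyl)oxy]-1-(hydroxymethyl)cyclohexane-1,3-diol, 17 benzoyl chloride
Product: 18 [(1S,2S,3R,6R)-3-(benzoyloxy)-2,6-bis[(tert-butyldimethylsilyl)oxy]-1-hydroxycyclohexyl]methyl benzoate
Conditions: BzCl (2.3 equiv), pyridine, DMAP (cat.), CH2Cl2, 0 °C → rt
Reagents that add atoms: benzoyl chloride 17, O=C(Cl)c1ccccc1
Why: DMAP-catalysed nucleophilic acyl substitution esterifies the primary C7 and the secondary C3 hydroxyl, whereas the tertiary C1 hydroxyl between two silyloxy-bearing carbons is too hindered to react.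

Step 11
Reactants: 18 [(1S,2S,3R,6R)-3-(benzoyloxy)-2,6-bis[(tert-butyldimethylsilyl)oxy]-1-hydroxycyclohexyl]methyl benzoate
Product: 19 [(1S,2S,3R,6R)-3-(benzoyloxy)-1,2,6-trihydroxycyclohexyl]methyl benzoate (CNP0264996.1)
Conditions: HF·pyridine, THF/pyridine, 0 °C → rt
Reagents that add atoms: none
Why: Acidic fluoride desilylation removes both secondary silyl ethers under non-basic conditions, so the benzoates neither migrate nor hydrolyse and no stereocentre is affected.

**Compound list**

1 | cyclopentene oxide (meso) | C1C[C@@H]2O[C@@H]2C1 | starting material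
2 | (R)-cyclopent-2-en-1-ol | C1C[C@@H](O)C=C1 | intermediate
3 | (R)-3-[(4-methoxybenzyl)oxy]cyclopent-1-ene | C1C[C@@H](OCc2ccc(OC)cc2)C=C1 | intermediate
4 | secondary ozonide, (2R)-2-[(4-methoxybenzyl)oxy]-6,7,8-trioxabicyclo[3.2.1]octane (bridgehead epimers) | O1C2CC[C@@H](OCc3ccc(OC)cc3)C1OO2 | intermediate (not isolated)
5 | (R)-2-[(4-methoxybenzyl)oxy]pentanedial | O=CCC[C@@H](OCc1ccc(OC)cc1)C=O | intermediate
6 | nitromethane | C[N+](=O)[O-] | starting material
7 | open-chain nitroaldol, (2R)-5-hydroxy-2-[(4-methoxybenzyl)oxy]-6-nitrohexanal (epimers at C5; drawn for first attack at the unsubstituted formyl group) | O=C[C@H](OCc1ccc(OC)cc1)CCC(O)C[N+](=O)[O-] | intermediate (not isolated)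
8 | (1R,2S,3R,4R)-4-[(4-methoxybenzyl)oxy]-2-nitrocyclohexane-1,3-diol | [O-][N+](=O)[C@H]1[C@H](O)CC[C@@H](OCc2ccc(OC)cc2)[C@@H]1O | intermediate
9 | (1R,2S,3R,4R)-1,3-bis[(tert-butyldimethylsilyl)oxy]-4-[(4-methoxybenzyl)oxy]-2-nitrocyclohexane | [O-][N+](=O)[C@H]1[C@H](O[Si](C)(C)C(C)(C)C)CC[C@@H](OCc2ccc(OC)cc2)[C@@H]1O[Si](C)(C)C(C)(C)C | intermediate
10 | potassium nitronate of 9 | [K+].[O-][N+]([O-])=C1[C@H](O[Si](C)(C)C(C)(C)C)CC[C@@H](OCc2ccc(OC)cc2)[C@@H]1O[Si](C)(C)C(C)(C)C | intermediate (not isolated)
11 | (2S,3R,6R)-2,6-bis[(tert-butyldimethylsilyl)oxy]-3-[(4-methoxybenzyl)oxy]cyclohexan-1-one | O=C1[C@H](O[Si](C)(C)C(C)(C)C)CC[C@@H](OCc2ccc(OC)cc2)[C@@H]1O[Si](C)(C)C(C)(C)C | intermediate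
12 | dibromomethane | BrCBr | starting material
13 | (1R,3R,4R)-1,3-bis[(tert-butyldimethylsilyl)oxy]-4-[(4-methoxybenzyl)oxy]-2-methylidenecyclohexane | C=C1[C@H](O[Si](C)(C)C(C)(C)C)CC[C@@H](OCc2ccc(OC)cc2)[C@@H]1O[Si](C)(C)C(C)(C)C | intermediate
14 | (1R,2R,4R)-2,4-bis[(tert-butyldimethylsilyl)oxy]-3-methylidenecyclohexan-1-ol | C=C1[C@H](O[Si](C)(C)C(C)(C)C)CC[C@@H](O)[C@@H]1O[Si](C)(C)C(C)(C)C | intermediate
15 | OsO2(TMEDA) diolate of 16 (cyclic osmate ester across the C1 and C7 oxygens) | C[N+]1(C)CC[N+](C)(C)[Os-2]12(=O)(=O)OC[C@]3(O2)[C@H](O[Si](C)(C)C(C)(C)C)CC[C@@H](O)[C@@H]3O[Si](C)(C)C(C)(C)C | intermediate (not isolated)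
16 | (1S,2S,3R,6R)-2,6-bis[(tert-butyldimethylsilyl)oxy]-1-(hydroxymethyl)cyclohexane-1,3-diol (C1,C7-diol with free C3 hydroxyl) | OC[C@]1(O)[C@H](O[Si](C)(C)C(C)(C)C)CC[C@@H](O)[C@@H]1O[Si](C)(C)C(C)(C)C | intermediate
17 | benzoyl chloride | O=C(Cl)c1ccccc1 | starting material
18 | [(1S,2S,3R,6R)-3-(benzoyloxy)-2,6-bis[(tert-butyldimethylsilyl)oxy]-1-hydroxycyclohexyl]methyl benzoate | O=C(OC[C@]1(O)[C@H](O[Si](C)(C)C(C)(C)C)CC[C@@H](OC(=O)c2ccccc2)[C@@H]1O[Si](C)(C)C(C)(C)C)c1ccccc1 | intermediate
19 | [(1S,2S,3R,6R)-3-(benzoyloxy)-1,2,6-trihydroxycyclohexyl]methyl benzoate | O=C(OC[C@]1(O)[C@H](O)CC[C@@H](OC(=O)c2ccccc2)[C@@H]1O)c1ccccc1 | target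

**Step count and risks**

Total steps: 11. Longest linear sequence: 11 steps (1 to 19).

Steps most likely to fail:

1. Step 9. What may go wrong: the hydrogen-bonded delivery needs the ring-flipped chair with C3–OH axial and 1,3-syn to the alkene. If undirected osmylation of the all-equatorial chair from its axial face competes, facial selectivity erodes towards the C1 epimer, and the doubly flanked alkene may also react sluggishly. Fallback, which delivers C7 as a nucleophile to the ketone instead of oxygen to the alkene: the route is left at ketone 11. Dimethylsulfonium methylide (Me3S+ I−, KN(SiMe3)2, THF, −20 → 0 °C, Corey–Chaykovsky epoxidation) should attack the carbonyl group along the axial trajectory, the equatorial side being screened by the two silyl groups. It closes to spiro-epoxide F1 with C7 axial and the C1 oxygen equatorial, trans to both neighbours. Opening of the epoxide at its primary carbon with cesium benzoate and benzoic acid (DMF, 80 °C) would give hydroxy benzoate F2. DDQ would then free the C3 hydroxyl to give diol monobenzoate F3, and benzoylation with 17 (pyridine, DMAP) returns to the route at 18.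

2. Step 6. What may go wrong: in the nitronate, allylic strain pushes the silyloxy groups axial, where β-elimination of silanolate to a nitroalkene becomes stereoelectronically easy; deprotonation of the hindered C1–H may also stay incomplete. Fallback, which uses reduction instead of nitronate chemistry: from 9, reduction of the nitro group (NiCl2·6H2O, NaBH4, MeOH, 0 °C) gives amine F4. Transaminative oxidative deamination with 3,5-di-tert-butyl-1,2-benzoquinone (MeOH/THF, rt; then aqueous oxalic acid) then converts it into ketone 11, where the route is rejoined.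

3. Step 4. What may go wrong: base-induced enolisation of the α-alkoxy aldehyde carbon during equilibration would erode the configurational purity at C3, and the equilibrium may not converge cleanly on one crystalline diastereomer. Fallback, a stepwise annulation with differentiated termini: from 3, ozonolysis in CH2Cl2/MeOH followed by TsOH and then NaHCO3/Me2S gives aldehyde acetal F5, in which the α-alkoxy formyl group is masked as its dimethyl acetal; the allylic ether is expected to steer carbonyl oxide formation to the remote carbon. Henry addition of 6 to the free formyl group, which has no α-stereocentre (KOtBu cat., THF, 0 °C), gives nitro alcohol acetal F6. Mild acetal hydrolysis (LiBF4, wet MeCN) releases open-chain nitroaldol 7, which is closed at once to 8 with a trace of base. The sensitive aldehyde then exists only in a molecule that already carries its intramolecular partner.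

Further compounds
F1 | step 9 | (3S,4S,5R,8R)-4,8-bis[(tert-butyldimethylsilyl)oxy]-5-[(4-methoxybenzyl)oxy]-1-oxaspiro[2.5]octane | C1O[C@]12[C@H](O[Si](C)(C)C(C)(C)C)CC[C@@H](OCc3ccc(OC)cc3)[C@@H]2O[Si](C)(C)C(C)(C)C
F2 | step 9 | [(1S,2S,3R,6R)-2,6-bis[(tert-butyldimethylsilyl)oxy]-1-hydroxy-3-[(4-methoxybenzyl)oxy]cyclohexyl]methyl benzoate | O=C(OC[C@]1(O)[C@H](O[Si](C)(C)C(C)(C)C)CC[C@@H](OCc2ccc(OC)cc2)[C@@H]1O[Si](C)(C)C(C)(C)C)c1ccccc1
F3 | step 9 | [(1S,2S,3R,6R)-2,6-bis[(tert-butyldimethylsilyl)oxy]-1,3-dihydroxycyclohexyl]methyl benzoate | O=C(OC[C@]1(O)[C@H](O[Si](C)(C)C(C)(C)C)CC[C@@H](O)[C@@H]1O[Si](C)(C)C(C)(C)C)c1ccccc1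
F4 | step 6 | (1S,2R,3R,6R)-2,6-bis[(tert-butyldimethylsilyl)oxy]-3-[(4-methoxybenzyl)oxy]cyclohexan-1-amine | N[C@H]1[C@H](O[Si](C)(C)C(C)(C)C)CC[C@@H](OCc2ccc(OC)cc2)[C@@H]1O[Si](C)(C)C(C)(C)C
F5 | step 4 | (R)-5,5-dimethoxy-4-[(4-methoxybenzyl)oxy]pentanal | O=CCC[C@@H](OCc1ccc(OC)cc1)C(OC)OC
F6 | step 4 | (5R)-6,6-dimethoxy-5-[(4-methoxybenzyl)oxy]-1-nitrohexan-2-ol (epimers at C2) | [O-][N+](=O)CC(O)CC[C@@H](OCc1ccc(OC)cc1)C(OC)OC
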